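The route rests on disconnecting the C2–C3 bond of the 2,3-dihydrobenzofuran (O1–C2–C3 fused to ring C). The feature exploited is the cis relationship between the ring B aryl on C2 and the CH2OH carbon on C3, a kinetic arrangement. A dirhodium carbene generated at the ring C benzylic carbon inserts into a C–H bond of the ring B O–CH2 group, closing the furan ring and setting C2 and C3 in one operation. The precursor is a ring C methyl aryldiazoacetate whose ortho oxygen carries the ring B benzyl group; ring B already bears the silyl-protected erythro (7R,8S) glycerol ether of benzyl-protected ring A, built by an Evans aldol and a Mitsunobu inversion.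

Key step: step 17

Assumption: the Rh2(PTTL)4 enantiomer in step 17 is the one that gives the (2R,3S) cis ester; a trial run shows which of the two mirror-image catalysts that is.

Remark on numbering: O1, C2, C3, C3a, C7a denote the dihydrofuran ring; C7 (benzylic), C8 and C9 denote the glycerol chain between rings A and B. TBS = tert-butyldimethylsilyl, TBSO = TBS–O.

Step 1
Reactants: 1 5-bromo-2-hydroxy-3-methoxybenzaldehyde
Product: 2 2-(benzyloxy)-5-bromo-3-methoxybenzaldehyde
Conditions: BnBr, K2CO3, DMF, rt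
Reagents that add atoms: benzyl bromide, BrCc1ccccc1
Why: Williamson ether synthesis on an acidic salicylaldehyde-type phenol; the benzyl group masks the phenol through the homologation and is later removed in the same hydrogenation that saturates the side chain.

Step 2
Reactants: 2 2-(benzyloxy)-5-bromo-3-methoxybenzaldehyde; 3 methyl (methylsulfanyl)methyl sulfoxide (FAMSO)
Product: 4 2-(benzyloxy)-5-bromo-1-methoxy-3-[2-(methylsulfanyl)-2-(methylsulfinyl)ethenyl]benzene
Conditions: Triton B (BnNMe3OH, 40% in MeOH, cat.), THF, reflux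
Reagents that add atoms: none
Why: Knoevenagel-type condensation of the non-enolisable aryl aldehyde with the sulfur-stabilised carbanion should give the ketene dithioacetal monoxide, a masked arylacetic ester, leaving the aryl bromide and benzyl ether untouched.

Step 3
Reactants: 4 2-(benzyloxy)-5-bromo-1-methoxy-3-[2-(methylsulfanyl)-2-(methylsulfinyl)ethenyl]benzene
Product: 5 methyl 2-[2-(benzyloxy)-5-bromo-3-methoxyphenyl]acetate
Conditions: HCl (ca. 1 M), MeOH, rt → 40 °C
Reagents that add atoms: methanol, CO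
Why: acid-promoted methanolysis of the ketene dithioacetal monoxide (C-protonation, Pummerer-type oxygen transfer from sulfur, loss of MeSSMe) should deliver the methyl arylacetate and so complete the one-carbon homologation; aryl benzyl ether and aryl bromide tolerate methanolic HCl.

Step 4
Reactants: 5 methyl 2-[2-(benzyloxy)-5-bromo-3-methoxyphenyl]acetate; 6 tert-butyldimethyl(prop-2-yn-1-yloxy)silane
Product: 7 methyl 2-[2-(benzyloxy)-3-methoxy-5-(3-TBSO-prop-1-yn-1-yl)phenyl]acetate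
Conditions: Pd(PhCN)2Cl2 (3 mol %), P(t-Bu)3 (6 mol %), CuI (2 mol %), i-Pr2NH, dioxane, rt
Reagents that add atoms: none
Why: Sonogashira coupling; the bulky electron-rich phosphine lets the electron-rich aryl bromide add oxidatively to zerovalent palladium at room temperature, where methyl ester and silyl ether are inert.

Step 5
Reactants: 7 methyl 2-[2-(benzyloxy)-3-methoxy-5-(3-TBSO-prop-1-yn-1-yl)phenyl]acetate
Product: 8 methyl 2-[2-hydroxy-3-methoxy-5-(3-TBSO-propyl)phenyl]acetate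
Conditions: H2 (1 atm), 10% Pd/C, EtOAc, rt
Reagents that add atoms: none
Why: heterogeneous hydrogenation should saturate the alkyne and hydrogenolyse the aryl benzyl ether in one operation, freeing the phenol for the later etherification while ester and TBS ether survive the neutral medium.

Step 6
Reactants: 9 methyl 4-hydroxy-3,5-dimethoxybenzoate (methyl syringate); 10 bromoacetic acid
Product: 11 2-[2,6-dimethoxy-4-(methoxycarbonyl)phenoxy]acetic acid
Conditions: NaH (2.5 equiv), THF, 0 °C → reflux; then aq. HCl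
Reagents that add atoms: none
Why: Williamson O-alkylation of the sodium phenoxide by sodium bromoacetate (SN2 at an α-halo carboxylate) under anhydrous conditions that leave the methyl benzoate, the latent ring B CH2OH, intact.

Step 7
Reactants: 11 2-[2,6-dimethoxy-4-(methoxycarbonyl)phenoxy]acetic acid; 12 (4R)-4-benzyl-1,3-oxazolidin-2-one
Product: 14 methyl 4-{2-[(4R)-4-benzyl-2-oxo-1,3-oxazolidin-3-yl]-2-oxoethoxy}-3,5-dimethoxybenzoate, via mixed pivalic anhydride 13 (not isolated)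
Conditions: PivCl, Et3N, THF, −20 °C; then LiCl, 12, −20 °C → rt
Reagents that add atoms: pivaloyl chloride, CC(C)(C)C(Cl)=O (atoms only in intermediate 13)
Why: N-acylation of the oxazolidinone through the mixed anhydride, which is attacked at the less hindered aryloxyacetyl carbonyl, installs the chiral auxiliary without strong base.

Step 8
Reactants: 14 methyl 4-{2-[(4R)-4-benzyl-2-oxo-1,3-oxazolidin-3-yl]-2-oxoethoxy}-3,5-dimethoxybenzoate; 15 4-(benzyloxy)-3-methoxybenzaldehyde
Product: 17 methyl 4-{[(1S,2R)-1-[4-(benzyloxy)-3-methoxyphenyl]-3-[(4R)-4-benzyl-2-oxo-1,3-oxazolidin-3-yl]-1-hydroxy-3-oxopropan-2-yl]oxy}-3,5-dimethoxybenzoate, via dibutylboron Z-enolate 16 (not isolated)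
Conditions: Bu2BOTf, i-Pr2NEt, CH2Cl2, −78 → 0 °C; then 15, −78 → 0 °C; pH 7 buffer, MeOH, H2O2, 0 °C
Reagents that add atoms: dibutylboron triflate, CCCCB(CCCC)OS(=O)(=O)C(F)(F)F (atoms only in intermediate 16)
Why: Evans syn glycolate aldol: the Z boron enolate reacts through a closed Zimmerman–Traxler chair in which the (R)-benzyl group of the dipole-opposed auxiliary shields one enolate face, setting C8 (the configuration of the target) and C7 (syn, i.e. threo) together.

Step 9
Reactants: 17 methyl 4-{[(1S,2R)-1-[4-(benzyloxy)-3-methoxyphenyl]-3-[(4R)-4-benzyl-2-oxo-1,3-oxazolidin-3-yl]-1-hydroxy-3-oxopropan-2-yl]oxy}-3,5-dimethoxybenzoate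
Product: 18 methyl 4-{[(1S,2S)-1-[4-(benzyloxy)-3-methoxyphenyl]-1,3-dihydroxypropan-2-yl]oxy}-3,5-dimethoxybenzoate (threo)
Conditions: NaBH4, THF–H2O (4:1), 0 °C → rt
Reagents that add atoms: none
Why: reductive cleavage of the N-acyloxazolidinone: borohydride reduces the activated exocyclic imide carbonyl to the primary alcohol while the electron-rich methyl benzoate is inert to NaBH4; the C8 descriptor changes from R to S only because the CIP ranking of its carbon neighbours switches.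

Step 10
Reactants: 18 methyl 4-{[(1S,2S)-1-[4-(benzyloxy)-3-methoxyphenyl]-1,3-dihydroxypropan-2-yl]oxy}-3,5-dimethoxybenzoate
Product: 19 methyl 4-{[(1S,2S)-1-[4-(benzyloxy)-3-methoxyphenyl]-1-hydroxy-3-TBSO-propan-2-yl]oxy}-3,5-dimethoxybenzoate
Conditions: TBSCl (1.05 equiv), imidazole, CH2Cl2, 0 °C
Reagents that add atoms: tert-butyldimethylsilyl chloride, CC(C)(C)[Si](C)(C)Cl
Why: selective silylation of the primary C9 hydroxyl over the hindered secondary benzylic C7 hydroxyl, on steric grounds.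

Step 11
Reactants: 19 methyl 4-{[(1S,2S)-1-[4-(benzyloxy)-3-methoxyphenyl]-1-hydroxy-3-TBSO-propan-2-yl]oxy}-3,5-dimethoxybenzoate
Product: 20 methyl 4-{[(1R,2S)-1-[4-(benzyloxy)-3-methoxyphenyl]-1-[(4-nitrobenzoyl)oxy]-3-TBSO-propan-2-yl]oxy}-3,5-dimethoxybenzoate
Conditions: 4-O2NC6H4CO2H, PPh3, DIAD, toluene, 0 °C → rt
Reagents that add atoms: 4-nitrobenzoic acid, OC(=O)c1ccc(cc1)[N+](=O)[O-]
Why: Mitsunobu inversion: SN2 displacement of the C7 alkoxyphosphonium by the acidic carboxylate inverts C7 and turns the threo into the erythro (7R,8S) series, the inductively withdrawing C8 aryloxy group disfavouring ionisation of the benzylic centre.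

Step 12
Reactants: 20 methyl 4-{[(1R,2S)-1-[4-(benzyloxy)-3-methoxyphenyl]-1-[(4-nitrobenzoyl)oxy]-3-TBSO-propan-2-yl]oxy}-3,5-dimethoxybenzoate
Product: 21 methyl 4-{[(1R,2S)-1-[4-(benzyloxy)-3-methoxyphenyl]-1-hydroxy-3-TBSO-propan-2-yl]oxy}-3,5-dimethoxybenzoate (erythro)
Conditions: K2CO3, MeOH, 0 °C → rt
Reagents that add atoms: none
Why: base-catalysed transesterification cleaves the activated 4-nitrobenzoate at the acyl carbon, so C7 keeps its new configuration, and exchange at the ring B methyl ester is degenerate.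

Step 13
Reactants: 21 methyl 4-{[(1R,2S)-1-[4-(benzyloxy)-3-methoxyphenyl]-1-hydroxy-3-TBSO-propan-2-yl]oxy}-3,5-dimethoxybenzoate
Product: 22 methyl 4-{[(1R,2S)-1-[4-(benzyloxy)-3-methoxyphenyl]-1,3-bis(TBSO)propan-2-yl]oxy}-3,5-dimethoxybenzoate
Conditions: TBSOTf, 2,6-lutidine, CH2Cl2, −78 → 0 °C
Reagents that add atoms: tert-butyldimethylsilyl triflate, CC(C)(C)[Si](C)(C)OS(=O)(=O)C(F)(F)F
Why: silylation of the hindered secondary benzylic alcohol needs the silyl triflate; the hindered base keeps the medium non-acidic, so the benzylic centre is not ionised.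

Step 14
Reactants: 22 methyl 4-{[(1R,2S)-1-[4-(benzyloxy)-3-methoxyphenyl]-1,3-bis(TBSO)propan-2-yl]oxy}-3,5-dimethoxybenzoate
Product: 23 (4-{[(1R,2S)-1-[4-(benzyloxy)-3-methoxyphenyl]-1,3-bis(TBSO)propan-2-yl]oxy}-3,5-dimethoxyphenyl)methanol
Conditions: DIBAL-H (3 equiv), CH2Cl2, −78 → −20 °C; Rochelle salt
Reagents that add atoms: none
Why: hydride reduction of the aryl ester to the benzylic alcohol; silyl and benzyl ethers are inert to DIBAL-H.

Step 15
Reactants: 23 (4-{[(1R,2S)-1-[4-(benzyloxy)-3-methoxyphenyl]-1,3-bis(TBSO)propan-2-yl]oxy}-3,5-dimethoxyphenyl)methanol; 8 methyl 2-[2-hydroxy-3-methoxy-5-(3-TBSO-propyl)phenyl]acetate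
Product: 24 methyl 2-{2-[(4-{[(1R,2S)-1-[4-(benzyloxy)-3-methoxyphenyl]-1,3-bis(TBSO)propan-2-yl]oxy}-3,5-dimethoxyphenyl)methoxy]-3-methoxy-5-(3-TBSO-propyl)phenyl}acetate
Conditions: PPh3, DIAD, THF, 0 °C → rt
Reagents that add atoms: none
Why: Mitsunobu etherification: the phenol is the only acidic partner and the only free hydroxyl of 23 is the primary benzylic one, which is displaced by SN2 at a CH2 carbon.

Step 16
Reactants: 24 methyl 2-{2-[(4-{[(1R,2S)-1-[4-(benzyloxy)-3-methoxyphenyl]-1,3-bis(TBSO)propan-2-yl]oxy}-3,5-dimethoxyphenyl)methoxy]-3-methoxy-5-(3-TBSO-propyl)phenyl}acetate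
Product: 25 methyl 2-diazo-2-{2-[(4-{[(1R,2S)-1-[4-(benzyloxy)-3-methoxyphenyl]-1,3-bis(TBSO)propan-2-yl]oxy}-3,5-dimethoxyphenyl)methoxy]-3-methoxy-5-(3-TBSO-propyl)phenyl}acetate
Conditions: p-ABSA, DBU, MeCN, 0 °C → rt
Reagents that add atoms: 4-acetamidobenzenesulfonyl azide (p-ABSA), CC(=O)Nc1ccc(cc1)S(=O)(=O)N=[N+]=[N-]
Why: Regitz diazo transfer: DBU deprotonates only the arylacetate CH2, the single carbon acid of sufficient acidity, and the sulfonyl azide delivers N2 to that carbon.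

Step 17
Reactants: 25 methyl 2-diazo-2-{2-[(4-{[(1R,2S)-1-[4-(benzyloxy)-3-methoxyphenyl]-1,3-bis(TBSO)propan-2-yl]oxy}-3,5-dimethoxyphenyl)methoxy]-3-methoxy-5-(3-TBSO-propyl)phenyl}acetate
Product: 26 methyl (2R,3S)-2-(4-{[(1R,2S)-1-[4-(benzyloxy)-3-methoxyphenyl]-1,3-bis(TBSO)propan-2-yl]oxy}-3,5-dimethoxyphenyl)-7-methoxy-5-(3-TBSO-propyl)-2,3-dihydro-1-benzofuran-3-carboxylate (2-aryl and 3-ester cis)
Conditions: Rh2(PTTL)4 (2 mol %, whichever enantiomer leads to the 2R,3S ester), toluene, −60 °C, slow addition of 25 (final ca. 0.02 M)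
Reagents that add atoms: none
Why: Rh2(PTTL)4, dirhodium tetrakis(N-phthaloyl-tert-leucinate), decomposes the diazo ester with loss of N2 to a donor/acceptor rhodium carbene, which draws hydride character from one hydrogen of the ring B O–CH2 group while the C2–C3 bond forms in the same concerted, asynchronous three-centre transition state. The closest known reaction type is the dirhodium-carboxylate-catalysed intramolecular 1,5 C–H insertion of methyl 2-(2-benzyloxyaryl)-2-diazoacetates, which gives cis 2-aryl-2,3-dihydrobenzofuran-3-carboxylates. The dihydrofuran ring (O1, C2, C3, C3a, C7a) closes by this 1,5-insertion through a five-membered cyclic transition state, the benzylic carbon being the fifth atom counted from the carbene carbon. C2 is set by which of the two diastereotopic benzylic hydrogens the chiral phthalimido-carboxylate pocket presents to the carbene and C3 by the carbene face that the same ligand wall leaves open; ester and ring B aryl end up cis because the product forms under kinetic control and leaves the metal without any base that could epimerise C3. The step needs site selectivity, cis diastereoselectivity and facial selectivity: the site is secured by the substrate, since only the O–CH2 hydrogens, activated by the ether oxygen and the electron-rich ring B, can reach the carbene in a five-membered array, while dilution at −60 °C suppresses intermolecular insertion next to the silyl and benzyl ethers and the remote C7 and C8 centres are too distant to oppose catalyst control.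

Step 18
Reactants: 26 methyl (2R,3S)-2-(4-{[(1R,2S)-1-[4-(benzyloxy)-3-methoxyphenyl]-1,3-bis(TBSO)propan-2-yl]oxy}-3,5-dimethoxyphenyl)-7-methoxy-5-(3-TBSO-propyl)-2,3-dihydro-1-benzofuran-3-carboxylate
Product: 27 [(2R,3R)-2-(4-{[(1R,2S)-1-[4-(benzyloxy)-3-methoxyphenyl]-1,3-bis(TBSO)propan-2-yl]oxy}-3,5-dimethoxyphenyl)-7-methoxy-5-(3-TBSO-propyl)-2,3-dihydro-1-benzofuran-3-yl]methanol (cis)
Conditions: DIBAL-H (3 equiv), CH2Cl2, −78 °C; Rochelle salt
Reagents that add atoms: none
Why: the Lewis-acidic, non-basic hydride reduces the ester through the aluminium hemiacetal to the alcohol at −78 °C without enolising C3, so the cis geometry is kept (the C3 descriptor changes from S to R only through the CIP ranking).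

Step 19
Reactants: 27 [(2R,3R)-2-(4-{[(1R,2S)-1-[4-(benzyloxy)-3-methoxyphenyl]-1,3-bis(TBSO)propan-2-yl]oxy}-3,5-dimethoxyphenyl)-7-methoxy-5-(3-TBSO-propyl)-2,3-dihydro-1-benzofuran-3-yl]methanol
Product: 28 (1R,2S)-1-[4-(benzyloxy)-3-methoxyphenyl]-2-{4-[(2R,3R)-3-(hydroxymethyl)-5-(3-hydroxypropyl)-7-methoxy-2,3-dihydro-1-benzofuran-2-yl]-2,6-dimethoxyphenoxy}propane-1,3-diol
Conditions: Bu4NF (TBAF), THF, 0 °C → rt
Reagents that add atoms: none
Why: fluoride-driven desilylation (strong Si–F bond) removes all three TBS ethers under conditions that touch neither the benzyl ether nor any stereocentre.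

Step 20
Reactants: 28 (1R,2S)-1-[4-(benzyloxy)-3-methoxyphenyl]-2-{4-[(2R,3R)-3-(hydroxymethyl)-5-(3-hydroxypropyl)-7-methoxy-2,3-dihydro-1-benzofuran-2-yl]-2,6-dimethoxyphenoxy}propane-1,3-diol
Product: 29 (1R,2S)-1-(4-hydroxy-3-methoxyphenyl)-2-{4-[(2R,3R)-3-(hydroxymethyl)-5-(3-hydroxypropyl)-7-methoxy-2,3-dihydro-1-benzofuran-2-yl]-2,6-dimethoxyphenoxy}propane-1,3-diol (CNP0301567.1)
Conditions: H2 (1 atm), 10% Pd/C, EtOAc–MeOH, rt
Reagents that add atoms: none
Why: hydrogenolysis of the aryl benzyl ether on palladium in a neutral medium is much faster than cleavage of the C7 carbinol or of the C2–O1 bond, so the free phenol should be released without loss of either.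

Compound list
1 | 5-bromo-2-hydroxy-3-methoxybenzaldehyde | COc1cc(Br)cc(C=O)c1O | starting material
2 | 2-(benzyloxy)-5-bromo-3-methoxybenzaldehyde | COc1cc(Br)cc(C=O)c1OCc1ccccc1 | intermediate
3 | methyl (methylsulfanyl)methyl sulfoxide (FAMSO, racemic at sulfur) | CSCS(C)=O | starting material
4 | 2-(benzyloxy)-5-bromo-1-methoxy-3-[2-(methylsulfanyl)-2-(methylsulfinyl)ethenyl]benzene (alkene geometry and sulfur configuration not controlled) | COc1cc(Br)cc(C=C(SC)S(C)=O)c1OCc1ccccc1 | intermediate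
5 | methyl 2-[2-(benzyloxy)-5-bromo-3-methoxyphenyl]acetate | COC(=O)Cc1cc(Br)cc(OC)c1OCc1ccccc1 | intermediate
6 | tert-butyldimethyl(prop-2-yn-1-yloxy)silane | C#CCO[Si](C)(C)C(C)(C)C | starting material
7 | methyl 2-[2-(benzyloxy)-3-methoxy-5-(3-TBSO-prop-1-yn-1-yl)phenyl]acetate | COC(=O)Cc1cc(C#CCO[Si](C)(C)C(C)(C)C)cc(OC)c1OCc1ccccc1 | intermediate
8 | methyl 2-[2-hydroxy-3-methoxy-5-(3-TBSO-propyl)phenyl]acetate | COC(=O)Cc1cc(CCCO[Si](C)(C)C(C)(C)C)cc(OC)c1O | intermediate
9 | methyl 4-hydroxy-3,5-dimethoxybenzoate (methyl syringate) | COC(=O)c1cc(OC)c(O)c(OC)c1 | starting material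
10 | bromoacetic acid | OC(=O)CBr | starting material
11 | 2-[2,6-dimethoxy-4-(methoxycarbonyl)phenoxy]acetic acid | COC(=O)c1cc(OC)c(OCC(=O)O)c(OC)c1 | intermediate
12 | (4R)-4-benzyl-1,3-oxazolidin-2-one | O=C1N[C@H](Cc2ccccc2)CO1 | starting material
13 | 2-[2,6-dimethoxy-4-(methoxycarbonyl)phenoxy]acetic pivalic anhydride | COC(=O)c1cc(OC)c(OCC(=O)OC(=O)C(C)(C)C)c(OC)c1 | intermediate
14 | methyl 4-{2-[(4R)-4-benzyl-2-oxo-1,3-oxazolidin-3-yl]-2-oxoethoxy}-3,5-dimethoxybenzoate | COC(=O)c1cc(OC)c(OCC(=O)N2[C@H](Cc3ccccc3)COC2=O)c(OC)c1 | intermediate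
15 | 4-(benzyloxy)-3-methoxybenzaldehyde | COc1cc(C=O)ccc1OCc1ccccc1 | starting material
16 | dibutylboron (Z)-enolate of imide 14 | COC(=O)c1cc(OC)c(O/C=C(\OB(CCCC)CCCC)N2[C@H](Cc3ccccc3)COC2=O)c(OC)c1 | intermediate
17 | methyl 4-{[(1S,2R)-1-[4-(benzyloxy)-3-methoxyphenyl]-3-[(4R)-4-benzyl-2-oxo-1,3-oxazolidin-3-yl]-1-hydroxy-3-oxopropan-2-yl]oxy}-3,5-dimethoxybenzoate | COc1cc([C@H](O)[C@H](C(=O)N2[C@H](Cc3ccccc3)COC2=O)Oc2c(OC)cc(C(=O)OC)cc2OC)ccc1OCc1ccccc1 | intermediate
18 | methyl 4-{[(1S,2S)-1-[4-(benzyloxy)-3-methoxyphenyl]-1,3-dihydroxypropan-2-yl]oxy}-3,5-dimethoxybenzoate | COc1cc([C@H](O)[C@H](CO)Oc2c(OC)cc(C(=O)OC)cc2OC)ccc1OCc1ccccc1 | intermediate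
19 | methyl 4-{[(1S,2S)-1-[4-(benzyloxy)-3-methoxyphenyl]-1-hydroxy-3-TBSO-propan-2-yl]oxy}-3,5-dimethoxybenzoate | COc1cc([C@H](O)[C@H](CO[Si](C)(C)C(C)(C)C)Oc2c(OC)cc(C(=O)OC)cc2OC)ccc1OCc1ccccc1 | intermediate
20 | methyl 4-{[(1R,2S)-1-[4-(benzyloxy)-3-methoxyphenyl]-1-[(4-nitrobenzoyl)oxy]-3-TBSO-propan-2-yl]oxy}-3,5-dimethoxybenzoate | COc1cc([C@@H](OC(=O)c2ccc(cc2)[N+](=O)[O-])[C@H](CO[Si](C)(C)C(C)(C)C)Oc2c(OC)cc(C(=O)OC)cc2OC)ccc1OCc1ccccc1 | intermediate
21 | methyl 4-{[(1R,2S)-1-[4-(benzyloxy)-3-methoxyphenyl]-1-hydroxy-3-TBSO-propan-2-yl]oxy}-3,5-dimethoxybenzoate | COc1cc([C@@H](O)[C@H](CO[Si](C)(C)C(C)(C)C)Oc2c(OC)cc(C(=O)OC)cc2OC)ccc1OCc1ccccc1 | intermediate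
22 | methyl 4-{[(1R,2S)-1-[4-(benzyloxy)-3-methoxyphenyl]-1,3-bis(TBSO)propan-2-yl]oxy}-3,5-dimethoxybenzoate | COc1cc([C@@H](O[Si](C)(C)C(C)(C)C)[C@H](CO[Si](C)(C)C(C)(C)C)Oc2c(OC)cc(C(=O)OC)cc2OC)ccc1OCc1ccccc1 | intermediate
23 | (4-{[(1R,2S)-1-[4-(benzyloxy)-3-methoxyphenyl]-1,3-bis(TBSO)propan-2-yl]oxy}-3,5-dimethoxyphenyl)methanol | COc1cc([C@@H](O[Si](C)(C)C(C)(C)C)[C@H](CO[Si](C)(C)C(C)(C)C)Oc2c(OC)cc(CO)cc2OC)ccc1OCc1ccccc1 | intermediate
24 | methyl 2-{2-[(4-{[(1R,2S)-1-[4-(benzyloxy)-3-methoxyphenyl]-1,3-bis(TBSO)propan-2-yl]oxy}-3,5-dimethoxyphenyl)methoxy]-3-methoxy-5-(3-TBSO-propyl)phenyl}acetate | COc1cc([C@@H](O[Si](C)(C)C(C)(C)C)[C@H](CO[Si](C)(C)C(C)(C)C)Oc2c(OC)cc(COc3c(OC)cc(CCCO[Si](C)(C)C(C)(C)C)cc3CC(=O)OC)cc2OC)ccc1OCc1ccccc1 | intermediate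
25 | methyl 2-diazo-2-{2-[(4-{[(1R,2S)-1-[4-(benzyloxy)-3-methoxyphenyl]-1,3-bis(TBSO)propan-2-yl]oxy}-3,5-dimethoxyphenyl)methoxy]-3-methoxy-5-(3-TBSO-propyl)phenyl}acetate | COc1cc([C@@H](O[Si](C)(C)C(C)(C)C)[C@H](CO[Si](C)(C)C(C)(C)C)Oc2c(OC)cc(COc3c(OC)cc(CCCO[Si](C)(C)C(C)(C)C)cc3C(=[N+]=[N-])C(=O)OC)cc2OC)ccc1OCc1ccccc1 | intermediate
26 | methyl (2R,3S)-2-(4-{[(1R,2S)-1-[4-(benzyloxy)-3-methoxyphenyl]-1,3-bis(TBSO)propan-2-yl]oxy}-3,5-dimethoxyphenyl)-7-methoxy-5-(3-TBSO-propyl)-2,3-dihydro-1-benzofuran-3-carboxylate (cis) | COc1cc([C@@H](O[Si](C)(C)C(C)(C)C)[C@H](CO[Si](C)(C)C(C)(C)C)Oc2c(OC)cc([C@@H]3Oc4c(OC)cc(CCCO[Si](C)(C)C(C)(C)C)cc4[C@@H]3C(=O)OC)cc2OC)ccc1OCc1ccccc1 | intermediate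
27 | [(2R,3R)-2-(4-{[(1R,2S)-1-[4-(benzyloxy)-3-methoxyphenyl]-1,3-bis(TBSO)propan-2-yl]oxy}-3,5-dimethoxyphenyl)-7-methoxy-5-(3-TBSO-propyl)-2,3-dihydro-1-benzofuran-3-yl]methanol (cis) | COc1cc([C@@H](O[Si](C)(C)C(C)(C)C)[C@H](CO[Si](C)(C)C(C)(C)C)Oc2c(OC)cc([C@@H]3Oc4c(OC)cc(CCCO[Si](C)(C)C(C)(C)C)cc4[C@@H]3CO)cc2OC)ccc1OCc1ccccc1 | intermediate
28 | (1R,2S)-1-[4-(benzyloxy)-3-methoxyphenyl]-2-{4-[(2R,3R)-3-(hydroxymethyl)-5-(3-hydroxypropyl)-7-methoxy-2,3-dihydro-1-benzofuran-2-yl]-2,6-dimethoxyphenoxy}propane-1,3-diol | COc1cc([C@@H](O)[C@H](CO)Oc2c(OC)cc([C@@H]3Oc4c(OC)cc(CCCO)cc4[C@@H]3CO)cc2OC)ccc1OCc1ccccc1 | intermediate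
29 | (1R,2S)-1-(4-hydroxy-3-methoxyphenyl)-2-{4-[(2R,3R)-3-(hydroxymethyl)-5-(3-hydroxypropyl)-7-methoxy-2,3-dihydro-1-benzofuran-2-yl]-2,6-dimethoxyphenoxy}propane-1,3-diol | COc1cc([C@@H](O)[C@H](CO)Oc2c(OC)cc([C@@H]3Oc4c(OC)cc(CCCO)cc4[C@@H]3CO)cc2OC)ccc1O | target

Total step count: 20. Longest linear sequence: 15 steps (steps 6 to 20, from methyl syringate 9); the ring C branch (steps 1 to 5) joins at step 15.

Steps most likely to fail

1. Step 17 (key step). The cis geometry may erode on this large substrate, through a competing trans-selective transition state or through epimerisation at C3 of the cis ester on handling. The catalyst may also discriminate incompletely between the two benzylic hydrogens; the wrong-face cis product is a diastereomer of 26 and would be removed by chromatography at 26 or 27. The fallback sets C3 by kinetic enolate protonation instead of by the insertion. It sets out from 25, which is cyclised as in step 17. Material that emerges as the trans ester F1, with the same C2 configuration, alone or mixed with 26, is deprotonated with LiN(SiMe3)2 in THF at −78 °C to the lithium ester enolate F2. Quenching at −78 °C with acetic acid should deliver the proton to C3 from the face opposite the C2 aryl group, which places the ester cis to the aryl and returns to the route at 26. Ring opening of the enolate is not expected, since loss of the ring oxygen would be the reverse of a 5-endo-trig closure.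

2. Step 11. The alkoxyphosphonium at the electron-rich benzylic C7 may ionise, giving partial retention, or eliminate to the enol ether, so inversion would be incomplete. The fallback replaces substitution by oxidation and chelation-controlled reduction. It sets out from 19, which Dess–Martin periodinane (NaHCO3, CH2Cl2, 0 °C) should oxidise to the aryl ketone F3 under neutral conditions that do not epimerise C8. Reduction with Zn(BH4)2 in Et2O at −78 °C should proceed through a five-membered zinc chelate between the ketone oxygen and the C8 aryl ether oxygen. Hydride then arrives from the side of the C8 hydrogen and gives the anti (erythro) alcohol, rejoining the route at 21 and making steps 11 and 12 unnecessary.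

3. Step 15. The redox condensation may stall with the doubly ortho-substituted phenol, and lactonisation of 8 or C-alkylation may compete. The fallback replaces it by a Williamson alkylation with a preformed electrophile. It sets out from 23, which MsCl, LiCl and 2,4,6-collidine in DMF at 0 °C should convert into the benzylic chloride F4. Alkylation of phenol 8 with F4 (K2CO3, Bu4NI cat., DMF, rt) returns to the route at 24.

Further compounds
F1 | step 17 | methyl (2R,3R)-2-(4-{[(1R,2S)-1-[4-(benzyloxy)-3-methoxyphenyl]-1,3-bis(TBSO)propan-2-yl]oxy}-3,5-dimethoxyphenyl)-7-methoxy-5-(3-TBSO-propyl)-2,3-dihydro-1-benzofuran-3-carboxylate (trans) | COc1cc([C@@H](O[Si](C)(C)C(C)(C)C)[C@H](CO[Si](C)(C)C(C)(C)C)Oc2c(OC)cc([C@@H]3Oc4c(OC)cc(CCCO[Si](C)(C)C(C)(C)C)cc4[C@H]3C(=O)OC)cc2OC)ccc1OCc1ccccc1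
F2 | step 17 | lithium ester enolate of F1 (C3 planar, C2 unchanged) | COc1cc([C@@H](O[Si](C)(C)C(C)(C)C)[C@H](CO[Si](C)(C)C(C)(C)C)Oc2c(OC)cc([C@@H]3Oc4c(OC)cc(CCCO[Si](C)(C)C(C)(C)C)cc4C3=C([O-])OC)cc2OC)ccc1OCc1ccccc1.[Li+]
F3 | step 11 | methyl 4-{[(2S)-1-[4-(benzyloxy)-3-methoxyphenyl]-1-oxo-3-TBSO-propan-2-yl]oxy}-3,5-dimethoxybenzoate | COc1cc(C(=O)[C@H](CO[Si](C)(C)C(C)(C)C)Oc2c(OC)cc(C(=O)OC)cc2OC)ccc1OCc1ccccc1
F4 | step 15 | 4-(benzyloxy)-1-[(1R,2S)-1,3-bis(TBSO)-2-[4-(chloromethyl)-2,6-dimethoxyphenoxy]propyl]-2-methoxybenzene | COc1cc([C@@H](O[Si](C)(C)C(C)(C)C)[C@H](CO[Si](C)(C)C(C)(C)C)Oc2c(OC)cc(CCl)cc2OC)ccc1OCc1ccccc1
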